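**Plan**

1. Retrosynthesis (ring locants: C1 ketone, C2 bears CH2OAc, C4 carbinol, C5/C6 oxirane carbons, C1' side-chain carbinol): cut C1–C6 first, then C3–C4 (coupling of two β-iodoacrylate-derived halves), then C5–C1' (iodo-aldol of farnesal with methyl propiolate).
2. Enabling feature: C4(OH)–C3=C2–C1(=O) is a γ-hydroxy enone with C1 and C4 cis on the double bond, i.e. a butenolide (ring O on C4, acyl carbon C1) opened by a carbon nucleophile; C6 is an oxirane CH that can carry lithium with retention.
3. Forward: iodo-aldol gives the C1'–C5(=C6)–C4 unit; a second iodoacrylate adds to the C4 aldehyde and lactonizes (butenolide ring O–C1–C2–C3–C4); epoxidation makes the oxirane; tin–lithium exchange at C6 and attack on the lactone carbonyl closes the carbocycle and frees the C4 hydroxyl; acetylation last.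
4. Stereochemistry: C1' by Sharpless kinetic resolution; C4 by 1,3-anti chelate-controlled chromium addition; C5 and C6 by matched hydroxyl-directed Sharpless epoxidation of the vinylstannane; C6 is kept by retentive exchange and acylation.

Key step: step 10

Remark: (2E,6E)-farnesol, methyl propiolate and paraformaldehyde are taken as commercial. Tartrate assignments follow the usual Sharpless rule for secondary allylic alcohols (erythro epoxy alcohol from the fast-reacting enantiomer).

**Step 1**
Reactants: 1 (2E,6E)-farnesol
Product: 2 (2E,6E)-farnesal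
Conditions: PhI(OAc)2 (1.1 equiv), TEMPO (10 mol%), CH2Cl2, rt
Reagents that add atoms: none
Why: TEMPO/PhI(OAc)2 oxidation of the allylic alcohol should give the enal without E/Z isomerization or over-oxidation.

**Step 2**
Reactants: 2 (2E,6E)-farnesal; 3 methyl propiolate
Product: 4 racemic methyl (2Z,4E,8E)-3-hydroxy-2-(iodomethylidene)-5,9,13-trimethyltetradeca-4,8,12-trienoate
Conditions: MgI2 (1.2 equiv), CH2Cl2, 0 °C; then H2O
Reagents that add atoms: magnesium iodide MgI2, [Mg+2].[I-].[I-]
Why: MgI2-promoted iodo-aldol (β-iodo Morita–Baylis–Hillman-type) reaction, in which iodide adds to the activated propiolate and the β-iodoallenolate adds 1,2 to the aldehyde anti to iodine, which should place iodine cis to the ester and create C1' as a racemate.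

**Step 3**
Reactants: 4 racemic iodo-aldol adduct
Product: 5 methyl (2Z,3S,4E,8E)-3-hydroxy-2-(iodomethylidene)-5,9,13-trimethyltetradeca-4,8,12-trienoate
Conditions: Ti(OiPr)4 (10 mol%), L-(+)-DIPT (15 mol%), t-BuOOH (0.6 equiv), 4 Å MS, CH2Cl2, −20 °C
Reagents that add atoms: none
Why: Sharpless kinetic resolution, in which the side-chain C4=C5 alkene is the only electron-rich alkene next to the carbinol (the iodoacrylate is inert) and is matched with L-(+)-tartrate for the (3R) enantiomer, so that enantiomer should be consumed as its epoxide and (3S)-5 recovered.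

**Step 4**
Reactants: 5 (3S)-iodo ester
Product: 6 (2E,3S,4E,8E)-2-(iodomethylidene)-5,9,13-trimethyltetradeca-4,8,12-triene-1,3-diol
Conditions: i-Bu2AlH (3.5 equiv), CH2Cl2, −78 °C; then H2O
Reagents that add atoms: none
Why: DIBAL-H 1,2-reduction of the enoate to the allylic alcohol at low temperature should leave the vinyl iodide and its geometry untouched.

**Step 5**
Reactants: 6 iodo diol
Product: 7 (2Z,3S,4E,8E)-3-hydroxy-2-(iodomethylidene)-5,9,13-trimethyltetradeca-4,8,12-trienal
Conditions: PhI(OAc)2 (1.1 equiv), TEMPO (10 mol%), CH2Cl2, 0 °C to rt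
Reagents that add atoms: none
Why: TEMPO/PhI(OAc)2 oxidation is selective for the primary allylic alcohol over the hindered secondary one and should give the enal with iodine still cis to the carbonyl.

**Step 6**
Reactants: 7 iodo enal
Product: 8 (2Z,3S,4E,8E)-3-hydroxy-5,9,13-trimethyl-2-[(tributylstannyl)methylidene]tetradeca-4,8,12-trienal
Conditions: Bu3SnSnBu3 (1.5 equiv), Pd(PPh3)4 (5 mol%), toluene, 60 °C
Reagents that add atoms: hexabutyldistannane, CCCC[Sn](CCCC)(CCCC)[Sn](CCCC)(CCCC)CCCC
Why: Palladium-catalysed stannylation (Stille-type iodide–tin exchange) by oxidative addition to zerovalent palladium, transmetalation with the distannane and reductive elimination should give the vinylstannane with retention of geometry and remove the iodide before the next coupling.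

**Step 7**
Reactants: 3 methyl propiolate
Product: 9 methyl (2Z)-2-(hydroxymethyl)-3-iodoprop-2-enoate
Conditions: (CH2O)n (2 equiv), MgI2 (1.2 equiv), CH2Cl2, rt; then H2O
Reagents that add atoms: formaldehyde (from paraformaldehyde), C=O; magnesium iodide MgI2, [Mg+2].[I-].[I-]
Why: The same MgI2-promoted iodo-aldol reaction as in step 2, with formaldehyde released from paraformaldehyde by the Lewis acid, should give the isomer with iodine cis to the ester.

**Step 8**
Reactants: 8 stannyl enal; 9 methyl (2Z)-2-(hydroxymethyl)-3-iodoprop-2-enoate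
Product: 11 (5S)-3-(hydroxymethyl)-5-[(1Z,3S,4E,8E)-3-hydroxy-5,9,13-trimethyl-1-(tributylstannyl)tetradeca-1,4,8,12-tetraen-2-yl]furan-2(5H)-one, via open-chain Z-hydroxy ester 10 (not isolated)
Conditions: CrCl2 (6 equiv), NiCl2 (2 mol%), DMSO/THF, rt; then H2O
Reagents that add atoms: none
Why: Nozaki–Hiyama–Kishi reaction in which the alkenylchromium from 9 (nickel-catalysed, divalent chromium) adds to the aldehyde with retention of alkene geometry while the free C1' hydroxyl holds chromium in a six-membered chelate, so that attack anti to the C1' alkenyl group should give the 1,3-anti (C4 S) carbinol, which lactonizes onto the cis ester.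

**Step 9**
Reactants: 11 stannyl butenolide
Product: 12 (5S)-3-(hydroxymethyl)-5-[(2R,3S)-2-[(1S,2E,6E)-1-hydroxy-3,7,11-trimethyldodeca-2,6,10-trien-1-yl]-3-(tributylstannyl)oxiran-2-yl]furan-2(5H)-one
Conditions: Ti(OiPr)4 (30 mol%), L-(+)-DIPT (36 mol%), t-BuOOH (1.5 equiv), 4 Å MS, CH2Cl2, −20 °C
Reagents that add atoms: tert-butyl hydroperoxide, CC(C)(C)OO
Why: Sharpless asymmetric epoxidation directed by the C1' hydroxyl, for which the electron-rich vinylstannane is the matched alkene of the (S) carbinol with L-(+)-tartrate (side-chain alkene mismatched, butenolide alkene electron-poor, lactone oxygen not a ligand), so syn oxygen transfer erythro to the carbinol should set C5 (R) and leave tin cis to the butenolide on the oxirane.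

**Step 10**
Reactants: 12 epoxystannane butenolide
Product: 15 (4S,5R,6R)-5,6-epoxy-4-hydroxy-2-(hydroxymethyl)-5-[(1S,2E,6E)-1-hydroxy-3,7,11-trimethyldodeca-2,6,10-trien-1-yl]cyclohex-2-en-1-one, via C6-lithiated oxirane 13 (not isolated), via bridged hemiketal alkoxide 14 (not isolated)
Conditions: n-BuLi (3.05 equiv), THF/Et2O, −100 to −78 °C; then AcOH (3.1 equiv), −78 °C
Reagents that add atoms: none
Why: Proposed new method: butyllithium first forms the two lithium alkoxides and then attacks tin, and the stannate releases the C6-lithiated oxirane 13 with retention (lithiated epoxides are pyramidal and configurationally stable at low temperature); C6–Li is cis to the butenolide on the oxirane and adds to the lactone carbonyl C1 to give the strained 7-oxabicyclo[2.2.1]heptene hemiketal alkoxide 14, whose collapse breaks the C1–O bond, forms the enone and releases the C4 alkoxide. The closest known reaction types are tin–lithium exchange of stannyl epoxides with trapping of the α-lithiated epoxide by carbonyl electrophiles, and anionic (Parham-type) ring closure of organolithiums onto esters or lactones; new is their combination in one molecule, with the exchange run in the presence of the lactone. The six-membered carbocycle closes in a 6-exo-trig mode at the C1=O group, and the transient second ring (the C1–O–C4 bridge) opens again in the same operation. No new stereocenter arises: C6 is carried over with retention and C4, C5 and C1' are untouched, so the cis fusion of the oxirane follows from the geometry of 12. The step needs the exchange at tin to outrun addition of butyllithium to the lactone and removal of the C4 proton (which would open the oxirane by elimination); the alkoxides formed first lower the electrophilicity and acidity of the substrate toward external reagent, the C1' alkoxide can hold butyllithium close to the stannane, and the lactone carbonyl is held within reach of C6 so that capture is intramolecular.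

**Step 11**
Reactants: 15 triol
Product: 16 target, [(4S,5R,6R)-5,6-epoxy-4-hydroxy-5-[(1S,2E,6E)-1-hydroxy-3,7,11-trimethyldodeca-2,6,10-trien-1-yl]-1-oxocyclohex-2-en-2-yl]methyl acetate
Conditions: Ac2O (1.1 equiv), 2,4,6-collidine, CH2Cl2, −20 °C
Reagents that add atoms: acetic anhydride, CC(=O)OC(C)=O
Why: Acylation with a hindered pyridine base at low temperature should acetylate only the primary allylic alcohol, the two secondary alcohols reacting much more slowly.

**Compound list**

1 | (2E,6E)-farnesol | OC/C=C(\C)CC/C=C(\C)CCC=C(C)C | starting material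
2 | (2E,6E)-farnesal | O=C/C=C(\C)CC/C=C(\C)CCC=C(C)C | intermediate
3 | methyl propiolate | C#CC(=O)OC | starting material
4 | racemic methyl (2Z,4E,8E)-3-hydroxy-2-(iodomethylidene)-5,9,13-trimethyltetradeca-4,8,12-trienoate (iodine cis to the ester) | COC(=O)/C(=C\I)C(O)/C=C(\C)CC/C=C(\C)CCC=C(C)C | intermediate
5 | methyl (2Z,3S,4E,8E)-3-hydroxy-2-(iodomethylidene)-5,9,13-trimethyltetradeca-4,8,12-trienoate | COC(=O)/C(=C\I)[C@@H](O)/C=C(\C)CC/C=C(\C)CCC=C(C)C | intermediate
6 | (2E,3S,4E,8E)-2-(iodomethylidene)-5,9,13-trimethyltetradeca-4,8,12-triene-1,3-diol | OC/C(=C\I)[C@@H](O)/C=C(\C)CC/C=C(\C)CCC=C(C)C | intermediate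
7 | (2Z,3S,4E,8E)-3-hydroxy-2-(iodomethylidene)-5,9,13-trimethyltetradeca-4,8,12-trienal | O=C/C(=C\I)[C@@H](O)/C=C(\C)CC/C=C(\C)CCC=C(C)C | intermediate
8 | (2Z,3S,4E,8E)-3-hydroxy-5,9,13-trimethyl-2-[(tributylstannyl)methylidene]tetradeca-4,8,12-trienal | O=C/C(=C\[Sn](CCCC)(CCCC)CCCC)[C@@H](O)/C=C(\C)CC/C=C(\C)CCC=C(C)C | intermediate
9 | methyl (2Z)-2-(hydroxymethyl)-3-iodoprop-2-enoate | COC(=O)/C(CO)=C\I | intermediate
10 | open-chain Z-hydroxy ester from 8 and 9 (formed as its chromium alkoxide, drawn as the alcohol) | COC(=O)/C(CO)=C\[C@H](O)/C(=C\[Sn](CCCC)(CCCC)CCCC)[C@@H](O)/C=C(\C)CC/C=C(\C)CCC=C(C)C | intermediate (not isolated)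
11 | (5S)-3-(hydroxymethyl)-5-[(1Z,3S,4E,8E)-3-hydroxy-5,9,13-trimethyl-1-(tributylstannyl)tetradeca-1,4,8,12-tetraen-2-yl]furan-2(5H)-one | OCC1=C[C@H](OC1=O)/C(=C\[Sn](CCCC)(CCCC)CCCC)[C@@H](O)/C=C(\C)CC/C=C(\C)CCC=C(C)C | intermediate
12 | (5S)-3-(hydroxymethyl)-5-[(2R,3S)-2-[(1S,2E,6E)-1-hydroxy-3,7,11-trimethyldodeca-2,6,10-trien-1-yl]-3-(tributylstannyl)oxiran-2-yl]furan-2(5H)-one | OCC1=C[C@H](OC1=O)[C@@]2([C@@H](O)/C=C(\C)CC/C=C(\C)CCC=C(C)C)O[C@H]2[Sn](CCCC)(CCCC)CCCC | intermediate
13 | C6-lithiated oxirane, dilithium dialkoxide of 12 after tin–lithium exchange | [Li]OCC1=C[C@H](OC1=O)[C@@]2([C@@H](O[Li])/C=C(\C)CC/C=C(\C)CCC=C(C)C)O[C@H]2[Li] | intermediate (not isolated)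
14 | bridged hemiketal alkoxide (7-oxabicyclo[2.2.1]hept-2-ene core with the oxirane endo, trilithium salt) | [Li]OCC1=C[C@@H]2O[C@@]1(O[Li])[C@@H]3O[C@]23[C@@H](O[Li])/C=C(\C)CC/C=C(\C)CCC=C(C)C | intermediate (not isolated)
15 | (4S,5R,6R)-5,6-epoxy-4-hydroxy-2-(hydroxymethyl)-5-[(1S,2E,6E)-1-hydroxy-3,7,11-trimethyldodeca-2,6,10-trien-1-yl]cyclohex-2-en-1-one | OCC1=C[C@H](O)[C@@]2([C@@H](O)/C=C(\C)CC/C=C(\C)CCC=C(C)C)O[C@H]2C1=O | intermediate
16 | [(4S,5R,6R)-5,6-epoxy-4-hydroxy-5-[(1S,2E,6E)-1-hydroxy-3,7,11-trimethyldodeca-2,6,10-trien-1-yl]-1-oxocyclohex-2-en-2-yl]methyl acetate | CC(=O)OCC1=C[C@H](O)[C@@]2([C@@H](O)/C=C(\C)CC/C=C(\C)CCC=C(C)C)O[C@H]2C1=O | target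

**Step count**

Total step count: 11. Longest linear sequence: 10 steps (steps 1–6 and 8–11, from 1).

**Three steps most likely to fail**

1. Step 10 (bears the label). Addition of butyllithium to the lactone carbonyl, or removal of the C4 proton followed by eliminative opening of the oxirane, may compete with tin–lithium exchange. The lithiated oxirane may also decompose as a carbenoid before it closes the ring. The fallback uses known chemistry, sets out from 12 and comes back at 15. Saponification of 12 (LiOH, 1.0 equiv, THF/H2O, 0 °C, no acidification) would give the dry lithium salt of the ring-opened (2Z)-4-hydroxy acid F1, whose carboxylate does not react with alkyllithiums at −78 °C. Treatment of F1 with n-BuLi (4.1 equiv, THF, −78 to −40 °C) would form the three alkoxides and effect tin–lithium exchange. The lithiated oxirane then adds to the lithium carboxylate (the classical ketone synthesis from organolithiums and lithium carboxylates, here intramolecular), and hydrolysis of the gem-diolate on work-up gives 15.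

2. Step 8. Facial selectivity at the aldehyde may be poor if the chromium chelate with the C1' hydroxyl is loose, and the vinylstannane may be lost through nickel-mediated coupling with the alkenyl iodide. The fallback sets out from 8 and 9 and comes back at 11. Substrate control is replaced by catalyst control: a catalytic asymmetric Nozaki–Hiyama–Kishi coupling with a chiral sulfonamide–oxazoline complex of CrCl2 (Mn as reductant, Cp2ZrCl2 as turnover reagent, NiCl2 at the lowest workable loading), using the ligand enantiomer matched with the 1,3-anti preference, followed by the same lactonization; it makes no compound beyond the list (F0).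

3. Step 7. Paraformaldehyde may depolymerize incompletely, formaldehyde may oligomerize on the magnesium alkoxide, and the Z geometry may erode. The fallback sets out from 8 and comes back at 15, moving the hydroxymethyl group to the end. Commercial methyl (2Z)-3-iodoprop-2-enoate is coupled with 8 under the conditions of step 8 to give the butenolide without the hydroxymethyl group F2. Epoxidation as in step 9 gives the epoxystannane F3, and ring closure as in step 10 (2.05 equiv n-BuLi) gives the C2-unsubstituted epoxy-enone diol F4. A Morita–Baylis–Hillman hydroxymethylation of F4 (aqueous formaldehyde, DMAP, THF, rt) at C2 then gives 15.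

**Further compounds**

F1 | step 10 | lithium salt of the ring-opened (2Z,4S)-4-hydroxy-2-(hydroxymethyl)but-2-enoic acid of 12 | [Li+].[O-]C(=O)/C(CO)=C\[C@H](O)[C@@]1([C@@H](O)/C=C(\C)CC/C=C(\C)CCC=C(C)C)O[C@H]1[Sn](CCCC)(CCCC)CCCC
F0 | step 8 | none | none
F2 | step 7 | analogue of 11 without the hydroxymethyl group (C3–H butenolide) | O=C1C=C[C@H](O1)/C(=C\[Sn](CCCC)(CCCC)CCCC)[C@@H](O)/C=C(\C)CC/C=C(\C)CCC=C(C)C
F3 | step 7 | analogue of 12 without the hydroxymethyl group | O=C1C=C[C@H](O1)[C@@]2([C@@H](O)/C=C(\C)CC/C=C(\C)CCC=C(C)C)O[C@H]2[Sn](CCCC)(CCCC)CCCC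
F4 | step 7 | analogue of 15 without the hydroxymethyl group (C2–H epoxy-enone diol) | C1=C[C@H](O)[C@@]2([C@@H](O)/C=C(\C)CC/C=C(\C)CCC=C(C)C)O[C@H]2C1=O
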